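## Retrosynthetic overview

1. The acid side chain comes from Wittig olefination and saponification of a neopentyl bicyclic aldehyde.
2. Ring B (cyclohexene, C6=C7) closes last, by ring-closing metathesis of an isopropenyl and a vinyl group.
3. The quaternary C4 and the C4–C5 bond come from a stereospecific 1,2-shift. The 1-phenylallyl carbon of a trisubstituted epoxide moves to the tertiary oxirane carbon, and the oxirane CH becomes CHO.
4. The epoxide comes from Shi epoxidation of a skipped triene. The triene is built by a boron-Wittig reaction on a cyclopentyl ethyl ketone and then iridium-catalysed allylic alkenylation with 1-phenylallyl alcohol, which sets C5.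
5. Ring A (cyclopentane) forms first, by conjugate addition and 5-exo-tet alkylation of an enone tosylate. That tosylate is made from (2S,4S)-pentane-2,4-diol cyclic sulfate, vinyl Grignard reagent and ethyl vinyl ketone.

Assumption: the SMILES defines the target as the (1R,3R,3aR,4S,5S,7aR,E) isomer, and commercial Grignard solutions count as starting materials. Hexahydroindene numbering: C1 and C3 are the CHMe carbons, C3a and C7a the ring fusion, C4 the quaternary carbon, C5 the CHPh carbon.

## Route

Step 1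
Reactants: 1 (2S,4S)-pentane-2,4-diol
Product: 3 (4S,6S)-4,6-dimethyl-1,3,2-dioxathiane 2,2-dioxide, via cyclic sulfite 2 (not isolated)
Conditions: SOCl2, CH2Cl2, 40 °C; then RuCl3·xH2O (0.1 mol %), NaIO4, MeCN/H2O, 0 °C
Reagents that add atoms: thionyl chloride O=S(Cl)Cl; sodium periodate [Na+].[O-]I(=O)(=O)=O
Why: Sharpless cyclic sulfate synthesis (sulfite formation, then ruthenium-catalysed oxidation) activates both C–O bonds of the C2-symmetric diol without touching its two stereocentres.

Step 2
Reactants: 3 (4S,6S)-4,6-dimethyl-1,3,2-dioxathiane 2,2-dioxide; 4 vinylmagnesium bromide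
Product: 6 (2S,4R)-4-methylhex-5-en-2-ol, via alkyl sulfate salt 5 (not isolated)
Conditions: 4 (1.5 equiv), Li2CuCl4 (5 mol %), THF, −40 to 0 °C; then 20% aq H2SO4/Et2O, 25 °C
Reagents that add atoms: none
Why: Copper-catalysed SN2 opening of the cyclic sulfate inverts one of the two homotopic carbinol carbons (sets C1 of the target), the anionic monoalkyl sulfate resists a second attack, and acid hydrolysis by S–O cleavage frees the untouched (S)-alcohol.

Step 3
Reactants: 6 (2S,4R)-4-methylhex-5-en-2-ol
Product: 7 (2S,4R)-4-methylhex-5-en-2-yl 4-methylbenzenesulfonate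
Conditions: TsCl, Et3N, DMAP (cat.), CH2Cl2, 0 to 25 °C
Reagents that add atoms: 4-toluenesulfonyl chloride Cc1ccc(cc1)S(=O)(=O)Cl
Why: O-sulfonylation turns the secondary alcohol into a leaving group with retention, because the C–O bond is not broken.

Step 4
Reactants: 7 (2S,4R)-4-methylhex-5-en-2-yl 4-methylbenzenesulfonate; 8 pent-1-en-3-one (ethyl vinyl ketone)
Product: 9 (2S,4R,5E)-4-methyl-7-oxonon-5-en-2-yl 4-methylbenzenesulfonate
Conditions: 8 (3 equiv), second-generation Hoveyda–Grubbs catalyst (3 mol %), CH2Cl2, 40 °C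
Reagents that add atoms: none
Why: Olefin cross-metathesis of a terminal alkene with an electron-poor vinyl ketone is selective for the (E)-enone and tolerates the tosylate.

Step 5
Reactants: 9 (2S,4R,5E)-4-methyl-7-oxonon-5-en-2-yl 4-methylbenzenesulfonate; 10 prop-1-en-2-ylmagnesium bromide
Product: 12 1-[(1R,2R,3R,5R)-3,5-dimethyl-2-(prop-1-en-2-yl)cyclopentyl]propan-1-one, via magnesium enolate 11 (not isolated)
Conditions: 10 (2.4 equiv), CuBr·SMe2 (1.2 equiv), THF/Me2S, −78 °C; then DMPU, −78 to 25 °C
Reagents that add atoms: none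
Why: Michael-initiated ring closure, in which the cuprate adds through the Felkin–Anh-type conformer of the γ-stereocentre (CH2 chain anti to copper, methyl inside, H outside) and so places isopropenyl cis to the neighbouring methyl (sets C7a), the enolate then displaces the secondary tosylate 5-exo-tet with inversion (sets C3), and the epimerisable C3a settles with the acyl group trans to the bulky isopropenyl group.

Step 6
Reactants: 12 1-[(1R,2R,3R,5R)-3,5-dimethyl-2-(prop-1-en-2-yl)cyclopentyl]propan-1-one
Product: 14 potassium trifluoro[(1E)-2-[(1R,2R,3R,5R)-3,5-dimethyl-2-(prop-1-en-2-yl)cyclopentyl]but-1-en-1-yl]borate, via pinacol alkenylboronate 13 (not isolated)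
Conditions: CH2(Bpin)2, lithium 2,2,6,6-tetramethylpiperidide, THF, 0 °C; add 12, −78 to 25 °C; then KHF2, MeOH/H2O, 25 °C
Reagents that add atoms: bis[(pinacolato)boryl]methane CC1(C)OB(CB2OC(C)(C)C(C)(C)O2)OC1(C)C; potassium hydrogen difluoride [K+].[F-].F
Why: Boron-Wittig olefination (addition of the diborylmethyl anion, then syn B–O elimination) gives the trisubstituted alkenylboronate with boron trans to the larger cyclopentyl group, and fluoride exchange gives the crystalline trifluoroborate.

Step 7
Reactants: 15 benzaldehyde; 4 vinylmagnesium bromide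
Product: 16 rac-1-phenylprop-2-en-1-ol
Conditions: THF, −78 to 0 °C; H2O work-up
Reagents that add atoms: none
Why: Grignard 1,2-addition gives the racemic branched allylic alcohol, and its stereocentre is erased in the next step.

Step 8
Reactants: 14 potassium alkenyltrifluoroborate (from step 6); 16 rac-1-phenylprop-2-en-1-ol
Product: 17 [(3R,4E)-5-[(1R,2R,3R,5R)-3,5-dimethyl-2-(prop-1-en-2-yl)cyclopentyl]hepta-1,4-dien-3-yl]benzene
Conditions: [Ir(cod)Cl]2 (4 mol %), (S)-BINOL-derived dibenz[b,f]azepine phosphoramidite (P,olefin) ligand (16 mol %), n-Bu4NHSO4 and KHF2 (additives), 1,4-dioxane, 25 °C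
Reagents that add atoms: none
Why: Iridium-catalysed enantioconvergent allylic alkenylation through a π-allyl iridium species joins the alkenyl group to the branched terminus with retention of alkene geometry, and the ligand antipode alone fixes the benzylic centre (3R in 17, C5 of the target).

Step 9
Reactants: 17 [(3R,4E)-5-[(1R,2R,3R,5R)-3,5-dimethyl-2-(prop-1-en-2-yl)cyclopentyl]hepta-1,4-dien-3-yl]benzene
Product: 18 (2R,3R)-2-[(1R,2R,3R,5R)-3,5-dimethyl-2-(prop-1-en-2-yl)cyclopentyl]-2-ethyl-3-[(1S)-1-phenylprop-2-en-1-yl]oxirane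
Conditions: D-fructose-derived Shi ketone (30 mol %), KHSO5 (as Oxone, 2KHSO5·KHSO4·K2SO4), K2CO3, n-Bu4NHSO4 (cat.), MeCN–CH2(OMe)2/aq Na2B4O7 buffer, 0 °C
Reagents that add atoms: potassium peroxymonosulfate [K+].OOS(=O)(=O)[O-]
Why: Shi asymmetric epoxidation oxidises only the electron-rich trisubstituted alkene and, as for other (E)-trisubstituted alkenes, gives the (R,R)-oxirane, a face that A(1,3) strain also favours because C3–H eclipses the alkene towards ethyl and phenyl blocks the other face.

Step 10
Reactants: 18 (2R,3R)-2-[(1R,2R,3R,5R)-3,5-dimethyl-2-(prop-1-en-2-yl)cyclopentyl]-2-ethyl-3-[(1S)-1-phenylprop-2-en-1-yl]oxirane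
Product: 19 (2R,3S)-2-[(1R,2R,3R,5R)-3,5-dimethyl-2-(prop-1-en-2-yl)cyclopentyl]-2-ethyl-3-phenylpent-4-enal
Conditions: preformed methylaluminium bis(4-bromo-2,6-di-tert-butylphenoxide) (MABR, 20 mol %), CH2Cl2, −78 °C; quench at −78 °C
Reagents that add atoms: none
Why: Proposed new method: the bulky oxophilic aluminium Lewis acid binds the oxirane oxygen and stretches the tertiary C2–O bond, and the 1-phenylallyl carbon, which as a benzylic and allylic centre bridges a developing cation far better than H, moves suprafacially from C3 to the rear of C2 in a concerted 1,2-shift (inversion at C2, retention at the migrating carbon, C3 becomes CHO), so the (2R,3R)-epoxide is translated into the quaternary centre (C4 of the target) next to the intact benzylic centre (C5) while the phenoxide walls disfavour the hydride shift to the ketone; the closest known reaction type is the organoaluminium-promoted (MABR) Meinwald/semipinacol rearrangement of trisubstituted epoxides and epoxy silyl ethers to α-quaternary aldehydes, which has not been shown for a stereogenic, doubly activated migrating carbon in a polyene substrate.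

Step 11
Reactants: 19 (2R,3S)-2-[(1R,2R,3R,5R)-3,5-dimethyl-2-(prop-1-en-2-yl)cyclopentyl]-2-ethyl-3-phenylpent-4-enal
Product: 20 (1R,3R,3aR,4R,5S,7aR)-4-ethyl-1,3,7-trimethyl-5-phenyl-2,3,3a,4,5,7a-hexahydro-1H-indene-4-carbaldehyde
Conditions: second-generation Hoveyda–Grubbs catalyst (5 mol %), toluene, 80 °C
Reagents that add atoms: none
Why: Ring-closing metathesis of the vinyl and isopropenyl groups closes the trans-fused cyclohexene with its trisubstituted C6=C7 bond, creates no new stereocentre, and leaves the non-enolisable aldehyde untouched.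

Step 12
Reactants: 20 (1R,3R,3aR,4R,5S,7aR)-4-ethyl-1,3,7-trimethyl-5-phenyl-2,3,3a,4,5,7a-hexahydro-1H-indene-4-carbaldehyde
Product: 22 (E)-3-[(1R,3R,3aR,4S,5S,7aR)-4-ethyl-1,3,7-trimethyl-5-phenyl-2,3,3a,4,5,7a-hexahydro-1H-inden-4-yl]-2-methylprop-2-enoic acid, via ethyl ester 21 (not isolated)
Conditions: Ph3P=C(Me)CO2Et, toluene, 110 °C; then LiOH, THF/MeOH/H2O, 60 °C; HCl work-up
Reagents that add atoms: ethyl 2-(triphenylphosphoranylidene)propanoate CCOC(=O)C(C)=P(c1ccccc1)(c1ccccc1)c1ccccc1; lithium hydroxide [Li+].[OH-]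
Why: Wittig olefination with the stabilised ylide gives the (E)-trisubstituted enoate on the hindered aldehyde, and saponification in the same flask frees the acid without affecting any stereocentre (the C4 descriptor changes from R to S only through CIP priorities).

## Compound list

1 | (2S,4S)-pentane-2,4-diol | C[C@H](O)C[C@H](C)O | starting material
2 | (4S,6S)-4,6-dimethyl-1,3,2-dioxathiane 2-oxide | C[C@H]1C[C@H](C)OS(=O)O1 | intermediate
3 | (4S,6S)-4,6-dimethyl-1,3,2-dioxathiane 2,2-dioxide | C[C@H]1C[C@H](C)OS(=O)(=O)O1 | intermediate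
4 | vinylmagnesium bromide | C=C[Mg]Br | starting material
5 | bromomagnesium (2S,4R)-4-methylhex-5-en-2-yl sulfate | C=C[C@H](C)C[C@H](C)OS(=O)(=O)[O-].[Mg+2].[Br-] | intermediate
6 | (2S,4R)-4-methylhex-5-en-2-ol | C=C[C@H](C)C[C@H](C)O | intermediate
7 | (2S,4R)-4-methylhex-5-en-2-yl 4-methylbenzenesulfonate | C=C[C@H](C)C[C@H](C)OS(=O)(=O)c1ccc(C)cc1 | intermediate
8 | pent-1-en-3-one | C=CC(=O)CC | starting material
9 | (2S,4R,5E)-4-methyl-7-oxonon-5-en-2-yl 4-methylbenzenesulfonate | CCC(=O)/C=C/[C@H](C)C[C@H](C)OS(=O)(=O)c1ccc(C)cc1 | intermediate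
10 | prop-1-en-2-ylmagnesium bromide | C=C(C)[Mg]Br | starting material
11 | open-chain bromomagnesium enolate from 1,4-addition to 9 (tosylate still in place) | CCC([O-])=C[C@H](C(C)=C)[C@H](C)C[C@H](C)OS(=O)(=O)c1ccc(C)cc1.[Mg+2].[Br-] | intermediate
12 | 1-[(1R,2R,3R,5R)-3,5-dimethyl-2-(prop-1-en-2-yl)cyclopentyl]propan-1-one | CCC(=O)[C@H]1[C@H](C(C)=C)[C@H](C)C[C@H]1C | intermediate
13 | 2-[(1E)-2-[(1R,2R,3R,5R)-3,5-dimethyl-2-(prop-1-en-2-yl)cyclopentyl]but-1-en-1-yl]-4,4,5,5-tetramethyl-1,3,2-dioxaborolane | CC/C(=C\B2OC(C)(C)C(C)(C)O2)[C@H]1[C@H](C(C)=C)[C@H](C)C[C@H]1C | intermediate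
14 | potassium trifluoro[(1E)-2-[(1R,2R,3R,5R)-3,5-dimethyl-2-(prop-1-en-2-yl)cyclopentyl]but-1-en-1-yl]borate | CC/C(=C\[B-](F)(F)F)[C@H]1[C@H](C(C)=C)[C@H](C)C[C@H]1C.[K+] | intermediate
15 | benzaldehyde | O=Cc1ccccc1 | starting material
16 | rac-1-phenylprop-2-en-1-ol | C=CC(O)c1ccccc1 | intermediate
17 | [(3R,4E)-5-[(1R,2R,3R,5R)-3,5-dimethyl-2-(prop-1-en-2-yl)cyclopentyl]hepta-1,4-dien-3-yl]benzene | CC/C(=C\[C@@H](C=C)c2ccccc2)[C@H]1[C@H](C(C)=C)[C@H](C)C[C@H]1C | intermediate
18 | (2R,3R)-2-[(1R,2R,3R,5R)-3,5-dimethyl-2-(prop-1-en-2-yl)cyclopentyl]-2-ethyl-3-[(1S)-1-phenylprop-2-en-1-yl]oxirane | CC[C@@]2(O[C@@H]2[C@@H](C=C)c3ccccc3)[C@H]1[C@H](C(C)=C)[C@H](C)C[C@H]1C | intermediate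
19 | (2R,3S)-2-[(1R,2R,3R,5R)-3,5-dimethyl-2-(prop-1-en-2-yl)cyclopentyl]-2-ethyl-3-phenylpent-4-enal | CC[C@](C=O)([C@@H](C=C)c2ccccc2)[C@H]1[C@H](C(C)=C)[C@H](C)C[C@H]1C | intermediate
20 | (1R,3R,3aR,4R,5S,7aR)-4-ethyl-1,3,7-trimethyl-5-phenyl-2,3,3a,4,5,7a-hexahydro-1H-indene-4-carbaldehyde | CC[C@@]1(C=O)[C@H]2[C@H](C(C)=C[C@H]1c1ccccc1)[C@H](C)C[C@H]2C | intermediate
21 | ethyl (E)-3-[(1R,3R,3aR,4S,5S,7aR)-4-ethyl-1,3,7-trimethyl-5-phenyl-2,3,3a,4,5,7a-hexahydro-1H-inden-4-yl]-2-methylprop-2-enoate | CC[C@@]1(/C=C(\C)C(=O)OCC)[C@H]2[C@H](C(C)=C[C@H]1c1ccccc1)[C@H](C)C[C@H]2C | intermediate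
22 | (E)-3-[(1R,3R,3aR,4S,5S,7aR)-4-ethyl-1,3,7-trimethyl-5-phenyl-2,3,3a,4,5,7a-hexahydro-1H-inden-4-yl]-2-methylprop-2-enoic acid | CC[C@@]1(/C=C(\C)C(=O)O)[C@H]2[C@H](C(C)=C[C@H]1c1ccccc1)[C@H](C)C[C@H]2C | target

## Step count and risks

Total step count: 12.
Longest linear sequence: 11 (steps 1–6 and 8–12; step 7 is a one-step side branch).

**Step 5.** The C7a centre rests on acyclic Felkin–Anh control in which CH2R competes with methyl. The expected ratio is only about 4:1, and a sluggish copper/magnesium enolate may leave the ring closure incomplete.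

The fallback separates the two events and uses catalyst control.
- It sets out from 9. Rhodium-catalysed asymmetric 1,4-addition of potassium isopropenyltrifluoroborate is run with [Rh(cod)(OH)]2 and the BINAP antipode matched to the substrate bias, in toluene/H2O at 40 °C.
- This gives the open-chain keto tosylate F1.
- A separate cyclisation with KOtBu in THF closes the ring and equilibrates C3a.
- It comes back to the route at 12.

**Step 6.** The hindered, enolisable ketone 12 may be deprotonated instead of attacked, and the E/Z ratio may be modest.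

The fallback builds the same alkenylboronate from an alkyne.
- It sets out from 7. Cross-metathesis with but-3-en-2-one gives the methyl enone tosylate F2.
- The same cuprate ring closure gives the methyl ketone F3.
- Lithium diisopropylamide and ClP(O)(OEt)2 give the enol phosphate F4.
- More lithium diisopropylamide eliminates it to the ethynylcyclopentane F5.
- Known copper-catalysed syn carboboration (B2pin2, EtI, CuCl/Xantphos, NaOtBu) places boron on the terminal carbon and ethyl cis to it.
- It comes back to the route at 13, which KHF2 converts to 14.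

**Step 10 (the new step).** There are four ways it could fail.
- The shift may leak through a dissociated 1-phenylallyl cation and aluminium enolate pair, which would scramble the benzylic centre or give the linear cinnamyl isomer.
- A hydride shift may give the ketone.
- The isopropenyl group may capture the tertiary cation.
- A carbonyl-ene reaction of 19 may follow the shift.

The fallback gives up the epoxide and makes the C4–C5 bond intermolecularly by known chemistry.
- It sets out from 12. Wittig methoxymethylenation (Ph3P=CHOMe, THF) gives the enol ether F6.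
- Mild acid hydrolysis gives the α-branched aldehyde F7.
- The established iridium/primary-amine dual-catalytic α-allylation of α-branched aldehydes follows, using racemic 16, [Ir(cod)Cl]2, the same (P,olefin) ligand, a cinchona-derived primary amine and Cl3CCO2H in 1,2-dichloroethane. It sets both centres under catalyst control.
- It comes back to the route at 19, and steps 6, 8 and 9 then drop out.

## Further compounds

F1 | step 5 | (2S,4R,5S)-4-methyl-7-oxo-5-(prop-1-en-2-yl)nonan-2-yl 4-methylbenzenesulfonate | CCC(=O)C[C@H](C(C)=C)[C@H](C)C[C@H](C)OS(=O)(=O)c1ccc(C)cc1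
F2 | step 6 | (2S,4R,5E)-4-methyl-7-oxooct-5-en-2-yl 4-methylbenzenesulfonate | CC(=O)/C=C/[C@H](C)C[C@H](C)OS(=O)(=O)c1ccc(C)cc1
F3 | step 6 | 1-[(1R,2R,3R,5R)-3,5-dimethyl-2-(prop-1-en-2-yl)cyclopentyl]ethan-1-one | CC(=O)[C@H]1[C@H](C(C)=C)[C@H](C)C[C@H]1C
F4 | step 6 | 1-[(1R,2R,3R,5R)-3,5-dimethyl-2-(prop-1-en-2-yl)cyclopentyl]ethenyl diethyl phosphate | C=C(OP(=O)(OCC)OCC)[C@H]1[C@H](C(C)=C)[C@H](C)C[C@H]1C
F5 | step 6 | (1R,2R,3R,5R)-1-ethynyl-3,5-dimethyl-2-(prop-1-en-2-yl)cyclopentane | C#C[C@H]1[C@H](C(C)=C)[C@H](C)C[C@H]1C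
F6 | step 10 | (1R,2R,3R,5R)-1-(1-methoxybut-1-en-2-yl)-3,5-dimethyl-2-(prop-1-en-2-yl)cyclopentane (E/Z mixture) | CCC(=COC)[C@H]1[C@H](C(C)=C)[C@H](C)C[C@H]1C
F7 | step 10 | 2-[(1R,2R,3R,5R)-3,5-dimethyl-2-(prop-1-en-2-yl)cyclopentyl]butanal (C2 epimers) | CCC(C=O)[C@H]1[C@H](C(C)=C)[C@H](C)C[C@H]1C
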